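We begin at early times in the two earlier runs, teal and ochre, the readings we have for judging the three flasks.

| flask | starting material | gas | temperature | remark | time |
|---|---|---|---|---|---|
| teal | 0.067 M | 20 mM (held) | 85 °C | run made earlier |  |
| ochre | 0.15 M | 20 mM (held) | 102 °C | run made earlier |  |
| eta | 0.10 M | 20 mM (held) | 90 °C |  | 8.0 h |
| delta | 0.10 M | 20 mM (held) | 115 °C |  | 8.0 h |
| alpha | 0.10 M | 20 mM (held) |  | at 90 °C until 4.0 h, from then on at 115 °C | 8.0 h |

| run | time / h | target / % | starting material / % |
|---|---|---|---|
| teal | 0.833 | 0.4 | 94.9 |
| teal | 1.33 | 0 | 93.0 |
| teal | 2.00 | 0.5 | 89.6 |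
| teal | 2.50 | 0.1 | 87.1 |
| teal | 4.00 | 0 | 81.7 |
| teal | 6.00 | 0.3 | 73.9 |
| teal | 10.0 | 1.0 | 62.7 |
| ochre | 0.500 | 0 | 86.0 |
| ochre | 0.667 | 0 | 82.9 |
| ochre | 1.00 | 0.3 | 77.4 |
| ochre | 1.33 | 0.4 | 72.3 |
| ochre | 2.00 | 0.9 | 65.4 |
| ochre | 3.00 | 2.4 | 59.5 |
| ochre | 6.00 | 10.6 | 51.7 |

(scatter of a reading: 0.3 percentage points)

- amounts and yields of target count crystals too
- given per volume of solution although it is solid: crystals
- at the start none of partner is dissolved
- steps under discussion: crystals <-> target; partner -> second intermediate; open intermediate + second intermediate -> target; gas <-> partner; starting material <-> open intermediate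

* the flask with the highest amount of target, in percent of the starting material charged ("all alike" if they lie within 1.5 percentage points) (eta / delta / alpha / all alike)
* final target, as a percentage of the starting material charged, in eta
* final target, as a percentage of the starting material charged, in delta
* final target, as a percentage of the starting material charged, in alpha

In ochre, target stands at 2.4% after 3.00 h, and going on to 6.00 h multiplies it by 4.42, close to the 4.00 of a square law in time. Among the steps under discussion, such a law suits a rate carrying one concentration that climbs steadily: second intermediate, fed from partner while the gas is held at 20 mM. We expect that feed not to depend on the charge; at a given second intermediate the step to target is then pseudo-first-order in open intermediate, and we expect target in percent of the charge not to depend on the charge either.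

Our bench rule, for a flask at one temperature with the gas held at 20 mM, is therefore that target, as a fraction of the charge, is the square of t/τ, where t is the time and τ the square-law time. Teal's last reading, 1.0% with a scatter of 0.3 percentage points, gives τ = 100 h at 85 °C, and ochre's last reading gives 18.4 h at 102 °C. Taking the logarithm of τ as straight in temperature, we reckon 60.8 h at 90 °C and, for the time at which the square law would reach the whole charge at 115 °C, 5.06 h.

For eta, t/τ is 0.132, and the rule gives 1.74%. For delta it is 1.58, and the square, 250%, is more than the 100% charged, so the rule stops at this border and gives us no figure for delta. Alpha's hot stretch of 4.00 h, taken with delta's τ, gives a ratio of 0.791, smaller than delta's and larger than eta's, so we commit to the order delta, alpha, eta.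

The forecast named delta, with 2.2% in eta, 55% in delta and 33% in alpha, saying of delta “With depletion and saturation, about 55%”.

The flasks give 2.51% in eta, 55.7% in delta and 29.5% in alpha, the most target standing in delta.

    crystals ⇌ target, rate k1*(cs1 - [target]) while solid is left; crystals form when [target] > cs1 (solubility = 2.70 mM, k = 1.90 h⁻¹)
    partner → second intermediate (k = 0.190 h⁻¹, Ea = 116 kJ mol⁻¹)
    open intermediate + second intermediate → target (k = 0.860 L mol⁻¹ h⁻¹, Ea = 91.0 kJ mol⁻¹)
    gas ⇌ partner, rate k4*(csat - [partner]) (kL = 1.80 h⁻¹)
    starting material ⇌ open intermediate (K = 1.30, k = 0.0960 h⁻¹, Ea = 112 kJ mol⁻¹, ΔH = −41.0 kJ mol⁻¹)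
    (constants at 90 °C)

Delta, at t/τ of 1.58, holds 55.7% where the square read 250%, while eta, at 0.132, holds 2.51% against the rule's 1.74%. The neighbouring flask is delta kept at 130 °C, where the same reckoning gives τ = 1.14 h, so t/τ is 7.04, further past the border than delta, and after 8.00 h that flask holds 7.95% starting material and 89.8% target.

The numbers in the tables stem from a simulated flask with made-up constants, and the scatter is random.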